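## The problem

The target is epiguibourtinidol-(4β→8)-epicatechin: a 5-deoxy flavan-3-ol (rings A, C, B) joined through C4 to C8' of an epicatechin unit (rings D, F, E). It has five stereocentres, all R: C2, C3 and C4 in the upper unit (2,3-cis, 3,4-trans) and C2' and C3' in the lower unit (2,3-cis). The C2 aryl and C3 oxygen both sit on the α-face of ring C, so they can direct a nucleophile at C4 to the β-face. C2' and C3' lie beyond the flat ring D and cannot be controlled from the upper unit, so they need their own absolute control. In both units the 2,3-cis relationship is the less stable one, so neither pyran can be closed under equilibrating (cationic) conditions. The molecule carries seven phenols, two secondary alcohols, an acid-labile doubly benzylic C4–C8' bond and benzylic C2–O ethers. The late stages therefore have to be neutral and the protecting groups removable by hydrogenolysis or fluoride. The central difficulty is ring D (C4a', C5', C6', C7', C8', C8a'): its three oxygens must be told apart (O1' closes ring F, the C5' and C7' oxygens stay phenolic), and C8' rather than C6' must carry C4. That same ring is what makes the key step possible. A benzene with oxygens at C8a', C5' and C7', hydrogen at C6' and carbon substituents at C8' and C4a' is exactly the pattern a cyclobutenone–ynol ether benzannulation delivers. The single free phenol it produces comes from the ketene carbonyl and lies between the two carbon substituents.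

## Retrosynthesis

**Protecting groups (46 ⇐ 45 ⇐ 44).** The last bonds cut are O–benzyl and O–silyl. Every oxygen is carried as a benzyl ether except the one on C5', which arrives from the siloxyalkyne as a triisopropylsilyl ether. Buffered fluoride (44 → 45) and one hydrogenolysis (45 → 46) then finish the synthesis without acid.

**Ring F (44 ⇐ 43 ⇐ 42).** The O1'–C2' bond is cut. The alternative cut at C4'–C4a' would need an arene alkylation that again has to choose between ring D positions. With O1'–C2', regiochemistry is decided by which ring D oxygen is free. The forward step is an intramolecular Mitsunobu etherification with inversion. It therefore asks for the erythro carbinol (2'S,3'R) in 43 and for C8a'–OH as the only free phenol.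

**Ring D (42 ⇐ 24 + 37).** The C4a'–C8a' and C5'–C6' bonds are cut, which returns ring D to a four-carbon cyclobutenone 24 and a two-carbon siloxyalkyne 37. The competing cut, C4–C8' by arylation of a preformed phloroglucinol ring, has to discriminate C8' from C6' and O1' from the C5' oxygen. Here both questions are answered by how the ring is assembled. The two precursors are of similar size and no stereocentre is formed. The forward reaction must join the ketene carbon to the chain-bearing alkyne carbon, and 24 must carry the upper unit on its sp3 carbon. The isomer with the substituent on the alkene carbon would give the 4→6 series.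

**Cyclobutenone (24 ⇐ 16 + 21; 21 ⇐ 19 ⇐ 17).** The four-membered ring is cut into the aldoketene 23 (from acid 16 through acid chloride 22) and benzyl ethynyl ether 21. This [2+2] is regiospecific for the 4-substituted 3-alkoxycyclobutenone. A benzyl rather than a silyl group is placed on this oxygen (the future C7' oxygen) for three reasons: alkoxyethynes are the established partners of aldoketenes, whereas the parent siloxyethyne is not an established reagent; benzyl falls in the final hydrogenolysis; and it is smaller next to the crowded C8'. Ether 21 comes from benzyl alcohol 17 through the dichlorovinyl ether 19.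

**C4 side chain (16 ⇐ 15 ⇐ 14).** The C4–CH2 bond is cut to a C4 cation and an acetate enolate equivalent. The 4-methoxy flavan 14 is ionised and trapped by a ketene silyl acetal. The C2 aryl and C3 benzyloxy groups, both α, should direct attack to the β-face.

**Ring C (14 ⇐ 13 ⇐ 12 ⇐ 11).** The O1–C2 bond is cut by the same logic as for ring F: Mitsunobu closure with inversion of the erythro carbinol 13. The carbinol stereocentre comes from chelation-controlled reduction of the α-benzyloxy ketone 11.

**Upper carbon chain (11 ⇐ 8 + 9; 8 ⇐ 7 ⇐ 6 ⇐ 2 + 4; 2 ⇐ 1; 4 ⇐ 3).** The aryl ketone is cut to Weinreb amide 8 and the Grignard reagent 10 from bromide 9. The C3–C4 bond is cut by a syn glycolate aldol between imide 2 and aldehyde 4. This sets C3 and brings in the C4 oxygen as a future leaving group. No C–H oxidation at C4 of a 5-deoxy flavan is then needed, a position where C2 could compete.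

**Siloxyalkyne (37 ⇐ 34 ⇐ 33 ⇐ 32 ⇐ 29 + 30; 29 ⇐ 28 ⇐ 26 ⇐ 25).** The ynol ether is cut to the terminal alkyne 34 (acetylide oxidation, O-silylation). The carbinol comes from chelation-controlled reduction of ketone 32, and the ketone from Weinreb amide 29 and the Grignard reagent 31 from bromide 30. C3' is set by alkylation of glycolate imide 26 with propargyl bromide. Aldol and alkylation engage opposite enolate faces, so the upper unit uses the (R)-auxiliary (1) and the lower unit the (S)-auxiliary (25) to reach the same R configuration next to the benzyloxy group.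

## Roads not taken

**Alternative 1:** The cut is C4–C4a, closing ring C last. A Lewis acid would ionise the C4 carbinol of the open-chain aryl ether A1, in which O1, C2 and C3 are in place and C4 is already bonded to C8' of a benzylated epicatechin. Ring A would attack the cation para to its benzyloxy group to give the octabenzyl ether A2.
- Merits: the lower unit can come from natural epicatechin, so C2' and C3' are free of charge; C8' is fixed by a known selective halogenation; and A2 needs a single hydrogenolysis. On endgame length and on the lower stereocentres this road is better than the chosen one.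
- Weak points: C4 is created in the ring closure itself and must come out with ring D pseudo-axial and trans to the C3 oxygen, with no external nucleophile to approach anti to C3. Ring A can close at either position ortho to O1, giving the 7- or the 5-benzyloxy chromane. The cation is heavily stabilised by ring D while ring A is only a resorcinol ether, so closure is slow and reversible.
- Comparison: the chosen plan sets C4 on a preformed ring C, where the facial bias is established, and makes ring D regiochemistry structural.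

**Alternative 2:** The cut is C3'–C4' together with O1'–C2'. A chiral phosphoric acid would dehydrate the ring D salicyl alcohol A3 to an ortho-quinone methide, which would add the (Z)-enol acetate A4 to give the 3'-acetate A5.
- Merits: this is the most convergent road. Two bonds and both lower stereocentres form in one step, cis from the alkene geometry, and O1' is defined by the quinone methide.
- Weak points: A3 still requires the upper unit on one specific carbon of a phloroglucinol diether, so the regiochemical problem only moves earlier. A4 can react as a styrene (desired) or as an enol ester (giving the 2-acetoxy-3-aryl isomer). The catalyst must override or match five resident stereocentres. A Brønsted acid meets the acid-labile C4–C8' bond.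
- Comparison: this road would be several steps shorter. The chosen plan sets against that the fact that each stereocentre comes from a separate, checkable, substrate- or auxiliary-controlled step and that no acid is used after the two units are joined.

**Alternative 3:** The cut is C4'–C4a'. BF3·OEt2 would activate the terminal epoxide of the ring D aryl ether A6, and ring D would attack the epoxide CH2 through C4a' to give A7 with a free C3' hydroxyl.
- Merits: C2' and C3' are set beforehand and are not touched in the closure, so the 2,3-cis relationship is more secure than in a Mitsunobu closure. A7 is one hydrogenolysis from the target. On stereochemical safety of ring F this road is better.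
- Weak points: the O1'–C2' ether of A6 must itself be made by intermolecular SN2 at an electron-rich benzylic carbon with a hindered phenol. The phenol precursor again needs regioselective C-arylation of a phloroglucinol diether. The Lewis acid can open the epoxide in the 5-exo sense or ionise the benzylic C2'–O1' ether.
- Comparison: the chosen plan offers ring D regiochemistry by construction and a thermal, reagent-free C–C bond-forming step. It pays with a Mitsunobu closure whose inversion has to be watched.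

Key step: step 22

## Route

Remark on the chemistry: flavan numbering is used (upper unit rings A, C, B; lower unit rings D, F, E with primed locants). Cyclobutenone 24 is carried as a mixture of epimers at its sp3 ring carbon, a centre that is erased in step 22. Benzyl ethynyl ether 21 is handled only as a cold solution.

Step 1
Reactants: 1 (R)-4-benzyloxazolidin-2-one
Product: 2 (R)-4-benzyl-3-[2-(benzyloxy)acetyl]oxazolidin-2-one
Conditions: BnOCH2COCl, Et3N, DMAP (cat.), CH2Cl2, 0 °C → rt
Reagents that add atoms: benzyloxyacetyl chloride, O=C(Cl)COCc1ccccc1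
Why: DMAP-catalysed N-acylation of the oxazolidinone by an acid chloride; no stereocentre is touched.

Step 2
Reactants: 3 4-(benzyloxy)-2-hydroxybenzaldehyde
Product: 4 2-(allyloxy)-4-(benzyloxy)benzaldehyde
Conditions: allyl bromide, K2CO3, DMF, rt
Reagents that add atoms: allyl bromide, C=CCBr
Why: Williamson etherification of the only acidic site; the allyl ether tolerates boron enolates, AlMe3, Grignard and hydride reagents and is later removed by zerovalent palladium without touching benzyl ethers.

Step 3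
Reactants: 2 (R)-glycolate imide; 4 2-(allyloxy)-4-(benzyloxy)benzaldehyde
Product: 6 (R)-4-benzyl-3-[(2R,3S)-3-[2-(allyloxy)-4-(benzyloxy)phenyl]-2-(benzyloxy)-3-hydroxypropanoyl]oxazolidin-2-one, via boron enolate 5 (not isolated)
Conditions: Bu2BOTf, Et3N, CH2Cl2, −78 → 0 °C; 4, −78 → 0 °C; aq. NaH2PO4/Na2HPO4 buffer (pH 7), MeOH, 30% H2O2, 0 °C
Reagents that add atoms: none
Why: Evans syn aldol through the (Z)-boron enolate and a Zimmerman–Traxler transition state; the (R)-auxiliary sets the benzyloxy carbon (future C3) as R and the syn relationship fixes the carbinol (future C4). The C4 oxygen introduced here later serves as the leaving group.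

Step 4
Reactants: 6 syn aldol adduct
Product: 7 (2R,3S)-3-[2-(allyloxy)-4-(benzyloxy)phenyl]-2-(benzyloxy)-3-hydroxy-N-methoxy-N-methylpropanamide
Conditions: MeNH(OMe)·HCl, AlMe3, CH2Cl2, −20 → 0 °C; aq. potassium sodium tartrate
Reagents that add atoms: N,O-dimethylhydroxylamine hydrochloride, CNOC.Cl
Why: aluminium amide transamination of the imide to the Weinreb amide, assisted by the free β-hydroxyl; the auxiliary is released intact.

Step 5
Reactants: 7 β-hydroxy Weinreb amide
Product: 8 (2R,3S)-3-[2-(allyloxy)-4-(benzyloxy)phenyl]-2-(benzyloxy)-N,3-dimethoxy-N-methylpropanamide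
Conditions: Me3OBF4, 1,8-bis(dimethylamino)naphthalene, 4 Å molecular sieves, CH2Cl2, 0 °C → rt
Reagents that add atoms: trimethyloxonium tetrafluoroborate, C[O+](C)C.F[B-](F)(F)F
Why: O-methylation with an oxonium salt and a non-nucleophilic base; the absence of alkoxide avoids retro-aldol cleavage and epimerisation next to the amide.

Step 6
Reactants: 8 β-methoxy Weinreb amide; 9 1-(benzyloxy)-4-bromobenzene
Product: 11 (2R,3S)-3-[2-(allyloxy)-4-(benzyloxy)phenyl]-2-(benzyloxy)-1-[4-(benzyloxy)phenyl]-3-methoxypropan-1-one, via Grignard reagent 10 (not isolated)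
Conditions: 9, Mg, THF, 40 °C; then 8, THF, −20 → 0 °C; aq. NH4Cl
Reagents that add atoms: none
Why: Grignard addition to a Weinreb amide stops at the chelated tetrahedral adduct, so the ketone appears only on work-up and the α-centre is not exposed to base as a ketone.

Step 7
Reactants: 11 α-benzyloxy ketone
Product: 12 (1S,2S,3S)-3-[2-(allyloxy)-4-(benzyloxy)phenyl]-2-(benzyloxy)-1-[4-(benzyloxy)phenyl]-3-methoxypropan-1-ol (1,2-anti)
Conditions: Zn(BH4)2, Et2O, −30 → 0 °C
Reagents that add atoms: none
Why: chelation-controlled reduction (Cram cyclic model): zinc bridges the carbonyl and the α-benzyloxy oxygen and hydride enters from the face away from the C3 substituent, giving the anti (erythro) carbinol.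

Step 8
Reactants: 12 anti carbinol
Product: 13 5-(benzyloxy)-2-[(1S,2S,3S)-2-(benzyloxy)-3-[4-(benzyloxy)phenyl]-3-hydroxy-1-methoxypropyl]phenol
Conditions: Pd(PPh3)4 (cat.), morpholine, THF, rt
Reagents that add atoms: none
Why: palladium-catalysed deallylation through a π-allyl complex with morpholine as allyl acceptor; benzyl ethers and the carbinol are inert.

Step 9
Reactants: 13 phenol carbinol
Product: 14 (2R,3R,4S)-3,7-bis(benzyloxy)-2-[4-(benzyloxy)phenyl]-4-methoxychromane
Conditions: PPh3, DIAD, toluene, 0 °C → rt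
Reagents that add atoms: none
Why: intramolecular Mitsunobu etherification (6-exo-tet); the phenol displaces the activated carbinol with inversion, turning the erythro precursor into the 2,3-cis flavan with C2 as R. The neighbouring benzyloxy group and the non-polar solvent disfavour ionisation.

Step 10
Reactants: 14 4-methoxy flavan
Product: 15 methyl 2-[(2R,3R,4S)-3,7-bis(benzyloxy)-2-[4-(benzyloxy)phenyl]chroman-4-yl]acetate
Conditions: CH2=C(OMe)OSi(t-Bu)Me2, Me3SiOTf (cat.), CH2Cl2, −78 °C
Reagents that add atoms: 1-(tert-butyldimethylsilyloxy)-1-methoxyethene, C=C(OC)O[Si](C)(C)C(C)(C)C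
Why: Lewis acid ionisation of the C4 methyl ether to the benzylic cation stabilised by O1 and the C7 oxygen, followed by Mukaiyama-type capture by the ketene silyl acetal. Attack should come anti to the C3 benzyloxy and C2 aryl groups, both on the α-face, and so set the 4β configuration.

Step 11
Reactants: 15 methyl ester
Product: 16 2-[(2R,3R,4S)-3,7-bis(benzyloxy)-2-[4-(benzyloxy)phenyl]chroman-4-yl]acetic acid
Conditions: LiOH, THF/MeOH/H2O, rt; 1 M HCl to pH 4
Reagents that add atoms: lithium hydroxide, [Li+].[OH-]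
Why: ester saponification; C4 is β to the carboxyl group and cannot epimerise.

Step 12
Reactants: 17 benzyl alcohol
Product: 19 benzyl (E)-1,2-dichlorovinyl ether, via potassium benzyloxide 18 (not isolated)
Conditions: KH, THF, 0 °C; Cl2C=CHCl, −50 °C → rt
Reagents that add atoms: trichloroethylene, ClC=C(Cl)Cl
Why: the alkoxide adds to dichloroacetylene formed in situ from trichloroethylene (net addition–elimination), the standard entry to 1,2-dichlorovinyl ethers.

Step 13
Reactants: 19 benzyl (E)-1,2-dichlorovinyl ether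
Product: 21 benzyl ethynyl ether, via lithium acetylide 20 (not isolated)
Conditions: n-BuLi (2.2 equiv), THF, −78 → −40 °C; MeOH, −78 °C; kept as a solution below 0 °C
Reagents that add atoms: none
Why: dehydrochlorination followed by chlorine–lithium exchange gives the lithium alkoxyacetylide, which is protonated cold. The product is kept cold because benzyl alkynyl ethers undergo a [3,3] shift on warming.

Step 14
Reactants: 16 C4 acetic acid; 21 benzyl ethynyl ether
Product: 24 3-(benzyloxy)-4-[(2R,3R,4S)-3,7-bis(benzyloxy)-2-[4-(benzyloxy)phenyl]chroman-4-yl]cyclobut-2-en-1-one, via acid chloride 22 (not isolated), via ketene 23 (not isolated)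
Conditions: 1-chloro-N,N,2-trimethylpropenylamine, CH2Cl2, 0 °C → rt; then 21 (3 equiv), Et3N, CH2Cl2, 0 °C → rt
Reagents that add atoms: none
Why: neutral acid chloride formation, dehydrochlorination to the aldoketene and in-situ [2+2] cycloaddition with the ynol ether. The ketene carbonyl carbon bonds to the nucleophilic terminal alkyne carbon, so only the 4-substituted 3-alkoxycyclobutenone forms; this is the isomer that later places the upper unit on C8'.

Step 15
Reactants: 25 (S)-4-benzyloxazolidin-2-one
Product: 26 (S)-4-benzyl-3-[2-(benzyloxy)acetyl]oxazolidin-2-one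
Conditions: BnOCH2COCl, Et3N, DMAP (cat.), CH2Cl2, 0 °C → rt
Reagents that add atoms: benzyloxyacetyl chloride, O=C(Cl)COCc1ccccc1
Why: the same N-acylation as in step 1, on the enantiomeric auxiliary.

Step 16
Reactants: 26 (S)-glycolate imide
Product: 28 (S)-4-benzyl-3-[(R)-2-(benzyloxy)pent-4-ynoyl]oxazolidin-2-one, via sodium enolate 27 (not isolated)
Conditions: NaN(SiMe3)2, THF, −78 °C; propargyl bromide, −78 → −45 °C
Reagents that add atoms: propargyl bromide, C#CCBr
Why: Evans alkylation; the chelated (Z)-sodium enolate is alkylated on the face opposite the benzyl group of the auxiliary, which sets the future C3' as R.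

Step 17
Reactants: 28 alkylated imide
Product: 29 (R)-2-(benzyloxy)-N-methoxy-N-methylpent-4-ynamide
Conditions: MeNH(OMe)·HCl, AlMe3, CH2Cl2, −20 → 0 °C; aq. potassium sodium tartrate
Reagents that add atoms: N,O-dimethylhydroxylamine hydrochloride, CNOC.Cl
Why: aluminium amide transamination to the Weinreb amide with release of the auxiliary; the α-centre is not enolised under these conditions.

Step 18
Reactants: 29 Weinreb amide; 30 4-bromo-1,2-bis(benzyloxy)benzene
Product: 32 (R)-2-(benzyloxy)-1-[3,4-bis(benzyloxy)phenyl]pent-4-yn-1-one, via Grignard reagent 31 (not isolated)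
Conditions: 30, Mg, THF, 40 °C; then 29 (Grignard reagent in excess), THF, −20 → 0 °C; aq. NH4Cl
Reagents that add atoms: none
Why: Grignard addition to a Weinreb amide gives the ketone only on work-up; at this temperature an aryl Grignard reagent metallates the terminal alkyne only slowly, and any acetylide is reprotonated on quenching.

Step 19
Reactants: 32 α-benzyloxy ketone
Product: 33 (1S,2R)-2-(benzyloxy)-1-[3,4-bis(benzyloxy)phenyl]pent-4-yn-1-ol
Conditions: Zn(BH4)2, Et2O, −30 → 0 °C
Reagents that add atoms: none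
Why: chelation-controlled reduction as in step 7; hydride delivery to the zinc chelate of the carbonyl and the α-benzyloxy group gives the anti (erythro) carbinol with the future C2' as S.

Step 20
Reactants: 33 anti carbinol
Product: 34 triethylsilyl ether of 33
Conditions: Et3SiCl, imidazole, CH2Cl2, 0 °C → rt
Reagents that add atoms: chlorotriethylsilane, CC[Si](Cl)(CC)CC
Why: silylation of the secondary alcohol; the triethylsilyl ether keeps the hydroxyl away from ketenes in step 22 and can later be removed by mild acid without loss of an aryl triisopropylsilyl ether.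

Step 21
Reactants: 34 terminal alkyne
Product: 37 {[(4R,5S)-4-(benzyloxy)-5-[3,4-bis(benzyloxy)phenyl]-5-(triethylsilyloxy)pent-1-yn-1-yl]oxy}triisopropylsilane, via lithium acetylide 35 (not isolated), via lithium ynolate 36 (not isolated)
Conditions: n-BuLi, THF, −78 °C; LiOOt-Bu (from t-BuOOH and LiN(SiMe3)2), −78 → 0 °C; i-Pr3SiOTf, −78 → 0 °C
Reagents that add atoms: tert-butyl hydroperoxide, CC(C)(C)OO; triisopropylsilyl trifluoromethanesulfonate, CC(C)[Si](OS(=O)(=O)C(F)(F)F)(C(C)C)C(C)C
Why: electrophilic oxygen transfer from lithium tert-butyl peroxide to the acetylide gives the ynolate, which the bulky silyl triflate silylates on oxygen; this is the standard preparation of 1-siloxyalkynes from terminal alkynes.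

Step 22
Reactants: 24 3-(benzyloxy)-4-(chroman-4-yl)cyclobutenone; 37 siloxyalkyne
Product: 42 ring D phenol (C8a' hydroxyl free, C7' benzyl ether, C5' triisopropylsilyl ether, upper unit on C8', open lower chain on C4a'), via vinylketene 38 (not isolated), via vinylcyclobutenone 39 (not isolated), via dienylketene 40 (not isolated), via cyclohexadienone 41 (not isolated)
Conditions: 24 (1.0 equiv), 37 (1.3 equiv), degassed toluene, sealed vessel, 80 °C then 110 °C
Reagents that add atoms: none
Why: This is the Danheiser benzannulation of a cyclobutenone with a siloxyalkyne, known for resorcinol monosilyl ethers and used here with a 3-alkoxycyclobutenone so that a phloroglucinol ring results. Heat opens 24 by 4π-electrocyclic ring opening to vinylketene 38, with the bulky chromanyl group expected to rotate outward. The electrophilic ketene carbon then bonds to the nucleophilic, chain-bearing carbon of 37 and the ketene α-carbon to the siloxy-bearing carbon in a [2+2] cycloaddition, which gives 39 and forms C8a'–C4a' and C6'–C5'. Reversible 4π opening of 39 gives dienylketene 40, and ring D closes by 6π-electrocyclisation between the ketene carbon and the chromanyl-bearing terminus to give 41, which tautomerises to phenol 42. No stereocentre is created: the sp3 centre of 24 is erased, and C4 of the upper unit is never α to a carbonyl, so it keeps its configuration. The selectivity needed is the orientation of the [2+2] step, and the polarity of the ynol ether against the ketene carbonyl carbon secures it. The only free oxygen of ring D is therefore the one on C8a', between the upper unit on C8' and the chain on C4a'. The triethylsilyl ether ensures that no hydroxyl is present to add to the ketenes.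

Step 23
Reactants: 42 ring D phenol
Product: 43 phenol carbinol (C2' hydroxyl free)
Conditions: AcOH/THF/H2O (3:1:1), rt
Reagents that add atoms: none
Why: selective acid hydrolysis of the secondary alkyl triethylsilyl ether; aryl triisopropylsilyl and benzyl ethers are stable to aqueous acetic acid, and water as the nucleophile avoids solvolysis at the benzylic carbon.

Step 24
Reactants: 43 phenol carbinol
Product: 44 (2R,3R)-3,7-bis(benzyloxy)-8-[(2R,3R,4R)-3,7-bis(benzyloxy)-2-[4-(benzyloxy)phenyl]chroman-4-yl]-2-[3,4-bis(benzyloxy)phenyl]-5-(triisopropylsilyloxy)chromane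
Conditions: PPh3, DIAD, toluene, 0 °C → rt
Reagents that add atoms: none
Why: intramolecular Mitsunobu etherification (6-exo-tet) with inversion at C2' (S to R), which turns the erythro chain into the 2,3-cis pyran. Because the C8a' hydroxyl is the only free phenol, only the 4→8 isomer can form.

Step 25
Reactants: 44 protected dimer
Product: 45 C5' phenol (hepta-O-benzyl dimer)
Conditions: Bu4NF, AcOH, THF, 0 °C
Reagents that add atoms: none
Why: fluoride cleavage of the aryl silyl ether, buffered with acetic acid so that the phenoxide is not left under basic conditions.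

Step 26
Reactants: 45 hepta-O-benzyl dimer
Product: 46 epiguibourtinidol-(4β→8)-epicatechin
Conditions: H2 (1 atm), Pd(OH)2/C, THF/MeOH/H2O, rt
Reagents that add atoms: none
Why: hydrogenolysis of the seven benzyl ethers under neutral conditions, the standard final step for benzylated proanthocyanidins; no acid is present to cleave the C4–C8' bond.

## Compound list

1 | (R)-4-benzyloxazolidin-2-one | O=C1N[C@H](Cc2ccccc2)CO1 | starting material
2 | (R)-4-benzyl-3-[2-(benzyloxy)acetyl]oxazolidin-2-one | O=C(COCc1ccccc1)N1[C@H](Cc2ccccc2)COC1=O | intermediate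
3 | 4-(benzyloxy)-2-hydroxybenzaldehyde | O=Cc1ccc(OCc2ccccc2)cc1O | starting material
4 | 2-(allyloxy)-4-(benzyloxy)benzaldehyde | O=Cc1ccc(OCc2ccccc2)cc1OCC=C | intermediate
5 | (Z)-dibutylboron enolate of 2 | CCCCB(CCCC)O/C(=C\OCc1ccccc1)N1[C@H](Cc2ccccc2)COC1=O | intermediate
6 | (R)-4-benzyl-3-[(2R,3S)-3-[2-(allyloxy)-4-(benzyloxy)phenyl]-2-(benzyloxy)-3-hydroxypropanoyl]oxazolidin-2-one | O=C(N1[C@H](Cc2ccccc2)COC1=O)[C@H](OCc1ccccc1)[C@@H](O)c1ccc(OCc2ccccc2)cc1OCC=C | intermediate
7 | (2R,3S)-3-[2-(allyloxy)-4-(benzyloxy)phenyl]-2-(benzyloxy)-3-hydroxy-N-methoxy-N-methylpropanamide | CON(C)C(=O)[C@H](OCc1ccccc1)[C@@H](O)c1ccc(OCc2ccccc2)cc1OCC=C | intermediate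
8 | (2R,3S)-3-[2-(allyloxy)-4-(benzyloxy)phenyl]-2-(benzyloxy)-N,3-dimethoxy-N-methylpropanamide | CON(C)C(=O)[C@H](OCc1ccccc1)[C@@H](OC)c1ccc(OCc2ccccc2)cc1OCC=C | intermediate
9 | 1-(benzyloxy)-4-bromobenzene | Brc1ccc(OCc2ccccc2)cc1 | starting material
10 | [4-(benzyloxy)phenyl]magnesium bromide | Br[Mg]c1ccc(OCc2ccccc2)cc1 | intermediate
11 | (2R,3S)-3-[2-(allyloxy)-4-(benzyloxy)phenyl]-2-(benzyloxy)-1-[4-(benzyloxy)phenyl]-3-methoxypropan-1-one | O=C(c1ccc(OCc2ccccc2)cc1)[C@H](OCc1ccccc1)[C@@H](OC)c1ccc(OCc2ccccc2)cc1OCC=C | intermediate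
12 | (1S,2S,3S)-3-[2-(allyloxy)-4-(benzyloxy)phenyl]-2-(benzyloxy)-1-[4-(benzyloxy)phenyl]-3-methoxypropan-1-ol (1,2-anti) | O[C@@H](c1ccc(OCc2ccccc2)cc1)[C@H](OCc1ccccc1)[C@@H](OC)c1ccc(OCc2ccccc2)cc1OCC=C | intermediate
13 | 5-(benzyloxy)-2-[(1S,2S,3S)-2-(benzyloxy)-3-[4-(benzyloxy)phenyl]-3-hydroxy-1-methoxypropyl]phenol | O[C@@H](c1ccc(OCc2ccccc2)cc1)[C@H](OCc1ccccc1)[C@@H](OC)c1ccc(OCc2ccccc2)cc1O | intermediate
14 | (2R,3R,4S)-3,7-bis(benzyloxy)-2-[4-(benzyloxy)phenyl]-4-methoxychromane (2,3-cis, 4β-methoxy) | c1ccccc1COc1ccc([C@H]2Oc3cc(OCc4ccccc4)ccc3[C@H](OC)[C@H]2OCc2ccccc2)cc1 | intermediate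
15 | methyl 2-[(2R,3R,4S)-3,7-bis(benzyloxy)-2-[4-(benzyloxy)phenyl]chroman-4-yl]acetate (4β) | c1ccccc1COc1ccc([C@H]2Oc3cc(OCc4ccccc4)ccc3[C@H](CC(=O)OC)[C@H]2OCc2ccccc2)cc1 | intermediate
16 | 2-[(2R,3R,4S)-3,7-bis(benzyloxy)-2-[4-(benzyloxy)phenyl]chroman-4-yl]acetic acid | c1ccccc1COc1ccc([C@H]2Oc3cc(OCc4ccccc4)ccc3[C@H](CC(=O)O)[C@H]2OCc2ccccc2)cc1 | intermediate
17 | benzyl alcohol | OCc1ccccc1 | starting material
18 | potassium benzyloxide | [K+].[O-]Cc1ccccc1 | intermediate
19 | benzyl (E)-1,2-dichlorovinyl ether | Cl/C=C(/Cl)OCc1ccccc1 | intermediate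
20 | lithium (benzyloxy)acetylide | [Li]C#COCc1ccccc1 | intermediate
21 | benzyl ethynyl ether | C#COCc1ccccc1 | intermediate
22 | 2-[(2R,3R,4S)-3,7-bis(benzyloxy)-2-[4-(benzyloxy)phenyl]chroman-4-yl]acetyl chloride | c1ccccc1COc1ccc([C@H]2Oc3cc(OCc4ccccc4)ccc3[C@H](CC(=O)Cl)[C@H]2OCc2ccccc2)cc1 | intermediate
23 | 2-[(2R,3R,4S)-3,7-bis(benzyloxy)-2-[4-(benzyloxy)phenyl]chroman-4-yl]ethen-1-one (aldoketene) | c1ccccc1COc1ccc([C@H]2Oc3cc(OCc4ccccc4)ccc3[C@H](C=C=O)[C@H]2OCc2ccccc2)cc1 | intermediate
24 | 3-(benzyloxy)-4-[(2R,3R,4S)-3,7-bis(benzyloxy)-2-[4-(benzyloxy)phenyl]chroman-4-yl]cyclobut-2-en-1-one (both epimers at the cyclobutenone sp3 carbon) | c1ccccc1COc1ccc([C@H]2Oc3cc(OCc4ccccc4)ccc3[C@H](C4C(=O)C=C4OCc4ccccc4)[C@H]2OCc2ccccc2)cc1 | intermediate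
25 | (S)-4-benzyloxazolidin-2-one | O=C1N[C@@H](Cc2ccccc2)CO1 | starting material
26 | (S)-4-benzyl-3-[2-(benzyloxy)acetyl]oxazolidin-2-one | O=C(COCc1ccccc1)N1[C@@H](Cc2ccccc2)COC1=O | intermediate
27 | (Z)-sodium enolate of 26 | [Na+].[O-]/C(=C\OCc1ccccc1)N1[C@@H](Cc2ccccc2)COC1=O | intermediate
28 | (S)-4-benzyl-3-[(R)-2-(benzyloxy)pent-4-ynoyl]oxazolidin-2-one | C#CC[C@@H](OCc1ccccc1)C(=O)N1[C@@H](Cc2ccccc2)COC1=O | intermediate
29 | (R)-2-(benzyloxy)-N-methoxy-N-methylpent-4-ynamide | C#CC[C@@H](OCc1ccccc1)C(=O)N(C)OC | intermediate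
30 | 4-bromo-1,2-bis(benzyloxy)benzene | Brc1ccc(OCc2ccccc2)c(OCc2ccccc2)c1 | starting material
31 | [3,4-bis(benzyloxy)phenyl]magnesium bromide | Br[Mg]c1ccc(OCc2ccccc2)c(OCc2ccccc2)c1 | intermediate
32 | (R)-2-(benzyloxy)-1-[3,4-bis(benzyloxy)phenyl]pent-4-yn-1-one | C#CC[C@@H](OCc1ccccc1)C(=O)c1ccc(OCc2ccccc2)c(OCc2ccccc2)c1 | intermediate
33 | (1S,2R)-2-(benzyloxy)-1-[3,4-bis(benzyloxy)phenyl]pent-4-yn-1-ol (anti) | C#CC[C@@H](OCc1ccccc1)[C@@H](O)c1ccc(OCc2ccccc2)c(OCc2ccccc2)c1 | intermediate
34 | {[(1S,2R)-2-(benzyloxy)-1-[3,4-bis(benzyloxy)phenyl]pent-4-yn-1-yl]oxy}triethylsilane | C#CC[C@@H](OCc1ccccc1)[C@@H](O[Si](CC)(CC)CC)c1ccc(OCc2ccccc2)c(OCc2ccccc2)c1 | intermediate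
35 | lithium acetylide of 34 | [Li]C#CC[C@@H](OCc1ccccc1)[C@@H](O[Si](CC)(CC)CC)c1ccc(OCc2ccccc2)c(OCc2ccccc2)c1 | intermediate
36 | lithium (4R,5S)-4-(benzyloxy)-5-[3,4-bis(benzyloxy)phenyl]-5-(triethylsilyloxy)pent-1-yn-1-olate | [Li+].[O-]C#CC[C@@H](OCc1ccccc1)[C@@H](O[Si](CC)(CC)CC)c1ccc(OCc2ccccc2)c(OCc2ccccc2)c1 | intermediate
37 | {[(4R,5S)-4-(benzyloxy)-5-[3,4-bis(benzyloxy)phenyl]-5-(triethylsilyloxy)pent-1-yn-1-yl]oxy}triisopropylsilane | CC(C)[Si](C(C)C)(C(C)C)OC#CC[C@@H](OCc1ccccc1)[C@@H](O[Si](CC)(CC)CC)c1ccc(OCc2ccccc2)c(OCc2ccccc2)c1 | intermediate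
38 | (3Z)-3-(benzyloxy)-4-[(2R,3R,4S)-3,7-bis(benzyloxy)-2-[4-(benzyloxy)phenyl]chroman-4-yl]buta-1,3-dien-1-one (vinylketene) | c1ccccc1COc1ccc([C@H]2Oc3cc(OCc4ccccc4)ccc3[C@H](/C=C(\OCc3ccccc3)C=C=O)[C@H]2OCc2ccccc2)cc1 | intermediate
39 | 4-[(Z)-1-(benzyloxy)-2-(chroman-4-yl)vinyl]-2-[(2R,3S)-2-(benzyloxy)-3-[3,4-bis(benzyloxy)phenyl]-3-(triethylsilyloxy)propyl]-3-(triisopropylsilyloxy)cyclobut-2-en-1-one ([2+2] adduct; chromanyl as in 24) | c1ccccc1COc1ccc([C@H]2Oc3cc(OCc4ccccc4)ccc3[C@H](/C=C(\OCc3ccccc3)C3C(=O)C(C[C@@H](OCc5ccccc5)[C@@H](O[Si](CC)(CC)CC)c5ccc(OCc6ccccc6)c(OCc6ccccc6)c5)=C3O[Si](C(C)C)(C(C)C)C(C)C)[C@H]2OCc2ccccc2)cc1 | intermediate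
40 | 5-(benzyloxy)-2-[(2R,3S)-2-(benzyloxy)-3-[3,4-bis(benzyloxy)phenyl]-3-(triethylsilyloxy)propyl]-6-(chroman-4-yl)-3-(triisopropylsilyloxy)hexa-1,3,5-trien-1-one (dienylketene; chromanyl as in 24) | c1ccccc1COc1ccc([C@H]2Oc3cc(OCc4ccccc4)ccc3[C@H](/C=C(\OCc3ccccc3)/C=C(/O[Si](C(C)C)(C(C)C)C(C)C)C(=C=O)C[C@@H](OCc5ccccc5)[C@@H](O[Si](CC)(CC)CC)c5ccc(OCc6ccccc6)c(OCc6ccccc6)c5)[C@H]2OCc2ccccc2)cc1 | intermediate
41 | 5-(benzyloxy)-2-[(2R,3S)-2-(benzyloxy)-3-[3,4-bis(benzyloxy)phenyl]-3-(triethylsilyloxy)propyl]-6-(chroman-4-yl)-3-(triisopropylsilyloxy)cyclohexa-2,4-dien-1-one (chromanyl as in 24) | c1ccccc1COc1ccc([C@H]2Oc3cc(OCc4ccccc4)ccc3[C@H](C3C(OCc5ccccc5)=CC(O[Si](C(C)C)(C(C)C)C(C)C)=C(C[C@@H](OCc5ccccc5)[C@@H](O[Si](CC)(CC)CC)c5ccc(OCc6ccccc6)c(OCc6ccccc6)c5)C3=O)[C@H]2OCc2ccccc2)cc1 | intermediate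
42 | 3-(benzyloxy)-2-[(2R,3R,4R)-3,7-bis(benzyloxy)-2-[4-(benzyloxy)phenyl]chroman-4-yl]-6-[(2R,3S)-2-(benzyloxy)-3-[3,4-bis(benzyloxy)phenyl]-3-(triethylsilyloxy)propyl]-5-(triisopropylsilyloxy)phenol | c1ccccc1COc1ccc([C@H]2Oc3cc(OCc4ccccc4)ccc3[C@H](c3c(OCc5ccccc5)cc(O[Si](C(C)C)(C(C)C)C(C)C)c(C[C@@H](OCc5ccccc5)[C@@H](O[Si](CC)(CC)CC)c5ccc(OCc6ccccc6)c(OCc6ccccc6)c5)c3O)[C@H]2OCc2ccccc2)cc1 | intermediate
43 | 3-(benzyloxy)-2-[(2R,3R,4R)-3,7-bis(benzyloxy)-2-[4-(benzyloxy)phenyl]chroman-4-yl]-6-[(2R,3S)-2-(benzyloxy)-3-[3,4-bis(benzyloxy)phenyl]-3-hydroxypropyl]-5-(triisopropylsilyloxy)phenol | c1ccccc1COc1ccc([C@H]2Oc3cc(OCc4ccccc4)ccc3[C@H](c3c(OCc5ccccc5)cc(O[Si](C(C)C)(C(C)C)C(C)C)c(C[C@@H](OCc5ccccc5)[C@@H](O)c5ccc(OCc6ccccc6)c(OCc6ccccc6)c5)c3O)[C@H]2OCc2ccccc2)cc1 | intermediate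
44 | (2R,3R)-3,7-bis(benzyloxy)-8-[(2R,3R,4R)-3,7-bis(benzyloxy)-2-[4-(benzyloxy)phenyl]chroman-4-yl]-2-[3,4-bis(benzyloxy)phenyl]-5-(triisopropylsilyloxy)chromane | c1ccccc1COc1ccc([C@H]2Oc3cc(OCc4ccccc4)ccc3[C@H](c3c(OCc5ccccc5)cc(O[Si](C(C)C)(C(C)C)C(C)C)c5c3O[C@H](c3ccc(OCc6ccccc6)c(OCc6ccccc6)c3)[C@H](OCc3ccccc3)C5)[C@H]2OCc2ccccc2)cc1 | intermediate
45 | (2R,3R)-3,7-bis(benzyloxy)-8-[(2R,3R,4R)-3,7-bis(benzyloxy)-2-[4-(benzyloxy)phenyl]chroman-4-yl]-2-[3,4-bis(benzyloxy)phenyl]chroman-5-ol | c1ccccc1COc1ccc([C@H]2Oc3cc(OCc4ccccc4)ccc3[C@H](c3c(OCc5ccccc5)cc(O)c5c3O[C@H](c3ccc(OCc6ccccc6)c(OCc6ccccc6)c3)[C@H](OCc3ccccc3)C5)[C@H]2OCc2ccccc2)cc1 | intermediate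
46 | (2R,3R)-2-(3,4-dihydroxyphenyl)-8-[(2R,3R,4R)-3,7-dihydroxy-2-(4-hydroxyphenyl)chroman-4-yl]chromane-3,5,7-triol, epiguibourtinidol-(4β→8)-epicatechin | Oc1ccc([C@H]2Oc3cc(O)ccc3[C@H](c3c(O)cc(O)c4c3O[C@H](c3ccc(O)c(O)c3)[C@H](O)C4)[C@H]2O)cc1 | target

## Step count and least certain steps

Total: 26 steps. Longest linear sequence: 16 steps (steps 2–11, 14, 22–26, from aldehyde 3).

**Step 22 (key step).** The most likely failure is a mismatch of rates. A cyclobutenone that is also a vinylogous ester opens more slowly than an alkyl cyclobutenone. At the temperature it needs, the siloxyalkyne may be consumed by silyl migration to the silylketene. The [2+2] step also has to bring two bulky partners together, and the product phenol can be acylated by unreacted ketene.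
Fallback: it sets out from 14 and rejoins the route at 42. The same vinylketene is generated near room temperature without the four-membered ring, by 1,4-dehydrochlorination of an enoyl chloride. Compound 14 is alkylated at C4 (Me3SiOTf, CH2Cl2, −78 °C) by the γ-carbon of 3-(benzyloxy)-1-methoxy-1-(trimethylsilyloxy)buta-1,3-diene F1, which is made from methyl 3-(benzyloxy)but-2-enoate with LiN(i-Pr)2 and Me3SiCl. This gives methyl (E)-3-(benzyloxy)-4-(chroman-4-yl)but-2-enoate F2. LiOH gives the acid F3, and 1-chloro-N,N,2-trimethylpropenylamine gives the acid chloride F4. Et3N in the presence of 37 then removes the γ-proton to give 38, which continues through 39, 40 and 41 to 42.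

**Step 14.** The aldoketene may be lost by dimerisation, and the benzyl ynol ether by [3,3] rearrangement, before the two combine. The result would be low conversion to the cyclobutenone.
Fallback: it sets out from 16 and returns at 24. Ketene 23, generated as before, is trapped with commercial ethoxyacetylene, which is stable and can be used in large excess, to give the 3-ethoxycyclobutenone F5. Acid-catalysed vinylogous transesterification with benzyl alcohol (pyridinium p-toluenesulfonate, toluene, removal of ethanol) then gives 24. The exchange proceeds by addition–elimination at C3 and leaves the substituent on the sp3 carbon.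

**Step 24.** The activated C2' carbinol is a dialkoxybenzylic centre and the phenol is flanked on both sides. Partial ionisation before the slow ring closure would erode the inversion and give the 2,3-trans epimer, or lead to elimination. Step 9 runs the same closure on a simpler carbinol early in the route and gives an early reading of how well this class of alcohol holds to SN2 behaviour.
Fallback: it sets out from 14 and returns at 46. The cis-configured lower unit is taken from the chiral pool. (2R,3R)-5,7-Bis(benzyloxy)-2-[3,4-bis(benzyloxy)phenyl]chroman-3-ol F6 (tetra-O-benzylepicatechin, from epicatechin with benzyl bromide and K2CO3) is used in excess as the nucleophile toward the C4 cation of 14 (Me3SiOTf, CH2Cl2, −78 °C), which gives the hepta-O-benzyl dimer F7. Hydrogenolysis over Pd(OH)2/C then gives 46. This abandons the built-in regiocontrol: the 4→8 isomer must be separated from any 4→6 isomer.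

**Step 10.** The methyl ether of a 5-deoxy flavan ionises more slowly than that of a phloroglucinol-type flavan. The ketene silyl acetal may be destroyed by the Lewis acid before it is captured, leaving starting material or the flav-3-ene from proton loss.
Fallback: it sets out from 14 and returns at 16. Allyltrimethylsilane tolerates stoichiometric BF3·OEt2 at higher temperature and gives the 4β-allyl flavan F8. Oxidative cleavage (OsO4 cat., NaIO4, 2,6-lutidine, dioxane/H2O) gives the aldehyde F9, and NaClO2, NaH2PO4 and 2-methylbut-2-ene give 16.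

## Further compounds

F1 | step 22 | 3-(benzyloxy)-1-methoxy-1-(trimethylsilyloxy)buta-1,3-diene | C=C(OCc1ccccc1)C=C(OC)O[Si](C)(C)C
F2 | step 22 | methyl (E)-3-(benzyloxy)-4-[(2R,3R,4S)-3,7-bis(benzyloxy)-2-[4-(benzyloxy)phenyl]chroman-4-yl]but-2-enoate | c1ccccc1COc1ccc([C@H]2Oc3cc(OCc4ccccc4)ccc3[C@H](C/C(OCc3ccccc3)=C\C(=O)OC)[C@H]2OCc2ccccc2)cc1
F3 | step 22 | (E)-3-(benzyloxy)-4-[(2R,3R,4S)-3,7-bis(benzyloxy)-2-[4-(benzyloxy)phenyl]chroman-4-yl]but-2-enoic acid | c1ccccc1COc1ccc([C@H]2Oc3cc(OCc4ccccc4)ccc3[C@H](C/C(OCc3ccccc3)=C\C(=O)O)[C@H]2OCc2ccccc2)cc1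
F4 | step 22 | (E)-3-(benzyloxy)-4-[(2R,3R,4S)-3,7-bis(benzyloxy)-2-[4-(benzyloxy)phenyl]chroman-4-yl]but-2-enoyl chloride | c1ccccc1COc1ccc([C@H]2Oc3cc(OCc4ccccc4)ccc3[C@H](C/C(OCc3ccccc3)=C\C(=O)Cl)[C@H]2OCc2ccccc2)cc1
F5 | step 14 | 4-[(2R,3R,4S)-3,7-bis(benzyloxy)-2-[4-(benzyloxy)phenyl]chroman-4-yl]-3-ethoxycyclobut-2-en-1-one | c1ccccc1COc1ccc([C@H]2Oc3cc(OCc4ccccc4)ccc3[C@H](C3C(=O)C=C3OCC)[C@H]2OCc2ccccc2)cc1
F6 | step 24 | (2R,3R)-5,7-bis(benzyloxy)-2-[3,4-bis(benzyloxy)phenyl]chroman-3-ol | c1c(OCc2ccccc2)cc(OCc2ccccc2)c2c1O[C@H](c1ccc(OCc3ccccc3)c(OCc3ccccc3)c1)[C@H](O)C2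
F7 | step 24 | (2R,3R)-5,7-bis(benzyloxy)-8-[(2R,3R,4R)-3,7-bis(benzyloxy)-2-[4-(benzyloxy)phenyl]chroman-4-yl]-2-[3,4-bis(benzyloxy)phenyl]chroman-3-ol | c1ccccc1COc1ccc([C@H]2Oc3cc(OCc4ccccc4)ccc3[C@H](c3c(OCc5ccccc5)cc(OCc5ccccc5)c5c3O[C@H](c3ccc(OCc6ccccc6)c(OCc6ccccc6)c3)[C@H](O)C5)[C@H]2OCc2ccccc2)cc1
F8 | step 10 | (2R,3R,4S)-4-allyl-3,7-bis(benzyloxy)-2-[4-(benzyloxy)phenyl]chromane | c1ccccc1COc1ccc([C@H]2Oc3cc(OCc4ccccc4)ccc3[C@H](CC=C)[C@H]2OCc2ccccc2)cc1
F9 | step 10 | 2-[(2R,3R,4S)-3,7-bis(benzyloxy)-2-[4-(benzyloxy)phenyl]chroman-4-yl]acetaldehyde | c1ccccc1COc1ccc([C@H]2Oc3cc(OCc4ccccc4)ccc3[C@H](CC=O)[C@H]2OCc2ccccc2)cc1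
A1 | alternative 1 | (2R,3R)-2-(benzyloxy)-3-[3-(benzyloxy)phenoxy]-3-[4-(benzyloxy)phenyl]-1-[(2R,3R)-3,5,7-tris(benzyloxy)-2-[3,4-bis(benzyloxy)phenyl]chroman-8-yl]propan-1-ol (either C1 epimer) | c1ccccc1COc1ccc([C@@H](Oc2cccc(OCc3ccccc3)c2)[C@H](OCc2ccccc2)C(O)c2c(OCc3ccccc3)cc(OCc3ccccc3)c3c2O[C@H](c2ccc(OCc4ccccc4)c(OCc4ccccc4)c2)[C@H](OCc2ccccc2)C3)cc1
A2 | alternative 1 | octa-O-benzyl epiguibourtinidol-(4β→8)-epicatechin | c1ccccc1COc1ccc([C@H]2Oc3cc(OCc4ccccc4)ccc3[C@H](c3c(OCc5ccccc5)cc(OCc5ccccc5)c5c3O[C@H](c3ccc(OCc6ccccc6)c(OCc6ccccc6)c3)[C@H](OCc3ccccc3)C5)[C@H]2OCc2ccccc2)cc1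
A3 | alternative 2 | 3,5-bis(benzyloxy)-2-[(2R,3R,4R)-3,7-bis(benzyloxy)-2-[4-(benzyloxy)phenyl]chroman-4-yl]-6-(hydroxymethyl)phenol | c1ccccc1COc1ccc([C@H]2Oc3cc(OCc4ccccc4)ccc3[C@H](c3c(OCc5ccccc5)cc(OCc5ccccc5)c(CO)c3O)[C@H]2OCc2ccccc2)cc1
A4 | alternative 2 | (Z)-2-[3,4-bis(benzyloxy)phenyl]vinyl acetate | CC(=O)O/C=C\c1ccc(OCc2ccccc2)c(OCc2ccccc2)c1
A5 | alternative 2 | hepta-O-benzyl epiguibourtinidol-(4β→8)-epicatechin 3'-O-acetate | c1ccccc1COc1ccc([C@H]2Oc3cc(OCc4ccccc4)ccc3[C@H](c3c(OCc5ccccc5)cc(OCc5ccccc5)c5c3O[C@H](c3ccc(OCc6ccccc6)c(OCc6ccccc6)c3)[C@H](OC(C)=O)C5)[C@H]2OCc2ccccc2)cc1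
A6 | alternative 3 | (2R,3R,4R)-3,7-bis(benzyloxy)-2-[4-(benzyloxy)phenyl]-4-[2,4-bis(benzyloxy)-6-{(R)-[3,4-bis(benzyloxy)phenyl][(R)-oxiran-2-yl]methoxy}phenyl]chromane | c1ccccc1COc1ccc([C@H]2Oc3cc(OCc4ccccc4)ccc3[C@H](c3c(OCc5ccccc5)cc(OCc5ccccc5)cc3O[C@H](c3ccc(OCc6ccccc6)c(OCc6ccccc6)c3)[C@H]3CO3)[C@H]2OCc2ccccc2)cc1
A7 | alternative 3 | hepta-O-benzyl epiguibourtinidol-(4β→8)-epicatechin with free C3' hydroxyl | c1ccccc1COc1ccc([C@H]2Oc3cc(OCc4ccccc4)ccc3[C@H](c3c(OCc5ccccc5)cc(OCc5ccccc5)c5c3O[C@H](c3ccc(OCc6ccccc6)c(OCc6ccccc6)c3)[C@H](O)C5)[C@H]2OCc2ccccc2)cc1
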